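**Assumption:** the target has no stereocentre and is achiral, so no enantiocontrol is needed; acetophenone 1 is taken as a purchasable catalogue compound.

**Retrosynthetic overview**
1. Target 8 comes from flavonol 7 by O-methylation of the 3-OH (C3–O–CH3 disconnection).
2. Flavonol 7 comes from flavone 5 by C3–H to C3–OH oxidation (epoxidation, then acid isomerisation).
3. Flavone 5 comes from chalcone 3 by O1–C2 bond formation and dehydrogenation; ring C is the only ring built.
4. Chalcone 3 comes from an aldol disconnection into acetophenone 1 (ring A with all four methoxy groups) and benzaldehyde 2 (ring B).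
5. Ring order: rings A and B are bought, ring C is closed in step 2.

**Route**

Step 1
Reactants: 1 2'-hydroxy-3',4',5',6'-tetramethoxyacetophenone; 2 benzaldehyde
Product: 3 (E)-2'-hydroxy-3',4',5',6'-tetramethoxychalcone
Conditions: PhCHO (1.2 equiv), KOH (50% aq., 5 equiv), EtOH, 0 °C to rt, 24–48 h; then aq. HCl
Reagents that add atoms: none
Why: Claisen–Schmidt (crossed aldol) condensation of the ketone enolate with non-enolisable benzaldehyde, where E1cB dehydration gives the conjugated E-alkene under thermodynamic control and no stereocentre is formed.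

Step 2
Reactants: 3 (E)-2'-hydroxy-3',4',5',6'-tetramethoxychalcone
Product: 5 5,6,7,8-tetramethoxyflavone, via tetramethoxyflavanone 4 (not isolated)
Conditions: I2 (10 mol %), DMSO, 130 °C, 2–4 h
Reagents that add atoms: none
Why: Iodine-catalysed oxidative cyclisation, in which oxa-Michael addition of the phenol gives racemic flavanone 4, iodine dehydrogenates it to the flavone (erasing the C-2 stereocentre) and DMSO reoxidises HI to I2; catalytic iodine keeps the methyl ethers intact.

Step 3
Reactants: 5 5,6,7,8-tetramethoxyflavone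
Product: 7 3-hydroxy-5,6,7,8-tetramethoxyflavone, via flavone epoxide 6 (not isolated)
Conditions: DMDO (ca. 0.08 M in acetone, 3 equiv), CH2Cl2, 0 °C to rt, 12–24 h; evaporate; then p-TsOH·H2O (cat.), CHCl3, rt
Reagents that add atoms: dimethyldioxirane (DMDO), CC1(C)OO1
Why: Neutral electrophilic epoxidation of the C2=C3 bond by the dioxirane gives racemic epoxide 6, which acid opens at C-2 (oxocarbenium) and loss of H-3 gives the flavonol, destroying both epoxide stereocentres; ring A has no C–H bond to oxidise.

Step 4
Reactants: 7 3-hydroxy-5,6,7,8-tetramethoxyflavone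
Product: 8 3,5,6,7,8-pentamethoxyflavone
Conditions: MeI (3 equiv), K2CO3 (3 equiv), acetone, reflux, 8–12 h
Reagents that add atoms: iodomethane (MeI), CI
Why: Williamson ether synthesis, SN2 methylation of the acidic enolic 3-OH by MeI with K2CO3 as base; there is no other free OH and no stereocentre.

**Compound list**
1 | 2'-hydroxy-3',4',5',6'-tetramethoxyacetophenone, 1-(2-hydroxy-3,4,5,6-tetramethoxyphenyl)ethan-1-one | CC(=O)c1c(O)c(OC)c(OC)c(OC)c1OC | starting material
2 | benzaldehyde | O=Cc1ccccc1 | starting material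
3 | (E)-2'-hydroxy-3',4',5',6'-tetramethoxychalcone, (E)-1-(2-hydroxy-3,4,5,6-tetramethoxyphenyl)-3-phenylprop-2-en-1-one | O=C(/C=C/c1ccccc1)c1c(O)c(OC)c(OC)c(OC)c1OC | intermediate
4 | racemic 5,6,7,8-tetramethoxyflavanone (5,6,7,8-tetramethoxy-2-phenylchroman-4-one), formed in the flask | O=C1CC(c2ccccc2)Oc2c(OC)c(OC)c(OC)c(OC)c12 | intermediate
5 | 5,6,7,8-tetramethoxyflavone (5,6,7,8-tetramethoxy-2-phenyl-4H-chromen-4-one) | COc1c(OC)c(OC)c2c(=O)cc(-c3ccccc3)oc2c1OC | intermediate
6 | racemic 2,3-epoxy-5,6,7,8-tetramethoxyflavanone (2,3-epoxide of 5, cis-fused), formed in the flask | COc1c(OC)c(OC)c2c(c1OC)OC1(c3ccccc3)OC1C2=O | intermediate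
7 | 3-hydroxy-5,6,7,8-tetramethoxyflavone | COc1c(OC)c(OC)c2c(=O)c(O)c(-c3ccccc3)oc2c1OC | intermediate
8 | 3,5,6,7,8-pentamethoxyflavone | COc1c(OC)c(OC)c2c(=O)c(OC)c(-c3ccccc3)oc2c1OC | target

**Total step count:** 4. **Longest linear sequence:** 4 steps (1 to 8).

**Steps most likely to fail** (most risky first: step 3, step 2, step 1), given below in step order.

Step 1 risk: the ketone sits between two ortho substituents and reacts as a phenoxide-enolate dianion, so condensation can be slow and benzaldehyde can be lost to Cannizzaro reaction. The fallback sets out from 1 and masks the phenol first. MOMCl and iPr2NEt in CH2Cl2 give 1-[2-(methoxymethoxy)-3,4,5,6-tetramethoxyphenyl]ethan-1-one F1. Claisen–Schmidt condensation of this neutral ketone with 2 (KOH, EtOH, rt) gives (E)-1-[2-(methoxymethoxy)-3,4,5,6-tetramethoxyphenyl]-3-phenylprop-2-en-1-one F2. Acetal cleavage with HCl in MeOH at 50 °C releases the phenol, and the fallback comes back to the route at 3.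

Step 2 risk: HI formed at 130 °C can cleave the 5-methoxy group peri to the carbonyl, and ring closure can stall at flavanone 4 or divert to an aurone. The fallback sets out from 1 and avoids both the chalcone and the oxidation by building ring C at the right oxidation level. Benzoyl chloride in pyridine gives 2-acetyl-3,4,5,6-tetramethoxyphenyl benzoate F3. Baker–Venkataraman O-to-C acyl migration (KOH, pyridine, 50 °C) gives 1-(2-hydroxy-3,4,5,6-tetramethoxyphenyl)-3-phenylpropane-1,3-dione F4. Cyclodehydration with catalytic H2SO4 in AcOH at 100 °C brings the fallback back to the route at 5.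

Step 3 risk: epoxidation of the vinylogous-ester double bond by DMDO is slow, and the very electron-rich ring A may be over-oxidised by excess oxidant. The fallback sets out from 5 and replaces electrophilic oxidation with a C-3 carbanion. LiN(iPr)2 in THF at −78 °C gives 3-lithio-5,6,7,8-tetramethoxyflavone F5. Trapping with B(OMe)3 gives dimethyl (5,6,7,8-tetramethoxy-4-oxo-2-phenyl-4H-chromen-3-yl)boronate F6. Oxidation of the C–B bond in the same flask with H2O2 and AcOH (0 °C to rt) brings the fallback back to the route at 7.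

**Further compounds**
F1 | step 1 | 1-[2-(methoxymethoxy)-3,4,5,6-tetramethoxyphenyl]ethan-1-one | CC(=O)c1c(OCOC)c(OC)c(OC)c(OC)c1OC
F2 | step 1 | (E)-1-[2-(methoxymethoxy)-3,4,5,6-tetramethoxyphenyl]-3-phenylprop-2-en-1-one | O=C(/C=C/c1ccccc1)c1c(OCOC)c(OC)c(OC)c(OC)c1OC
F3 | step 2 | 2-acetyl-3,4,5,6-tetramethoxyphenyl benzoate | CC(=O)c1c(OC(=O)c2ccccc2)c(OC)c(OC)c(OC)c1OC
F4 | step 2 | 1-(2-hydroxy-3,4,5,6-tetramethoxyphenyl)-3-phenylpropane-1,3-dione | O=C(CC(=O)c1ccccc1)c1c(O)c(OC)c(OC)c(OC)c1OC
F5 | step 3 | 3-lithio-5,6,7,8-tetramethoxyflavone | COc1c(OC)c(OC)c2c(=O)c([Li])c(-c3ccccc3)oc2c1OC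
F6 | step 3 | dimethyl (5,6,7,8-tetramethoxy-4-oxo-2-phenyl-4H-chromen-3-yl)boronate | COB(OC)c1c(-c2ccccc2)oc2c(OC)c(OC)c(OC)c(OC)c2c1=O
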